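The gamma, beta and delta runs have been read, and the flask differs from the gamma run in transfer agent and in time.

| flask | solid monomer | transfer agent | initiator | remark | time |
|---|---|---|---|---|---|
| gamma | 0.25 M | 0.050 M | 0.95 mol% | run made earlier |  |
| beta | 0.25 M | 0.11 M | 0.95 mol% | run made earlier |  |
| delta | 0.50 M | 0.075 M | 0.95 mol% | run made earlier |  |
| flask | 0.25 M | 0.0750 M | 0.95 mol% |  | 50 min |

| run | time / min | monomer in chains / % |
|---|---|---|
| gamma | 3.00 | 0 |
| gamma | 5.00 | 0.5 |
| gamma | 8.00 | 0 |
| gamma | 12.0 | 1.6 |
| gamma | 15.0 | 1.6 |
| gamma | 25.0 | 5.0 |
| gamma | 40.0 | 8.6 |
| beta | 2.00 | 0.1 |
| beta | 6.00 | 0 |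
| beta | 12.0 | 0.1 |
| beta | 15.0 | 0.8 |
| beta | 25.0 | 3.0 |
| beta | 30.0 | 4.2 |
| beta | 40.0 | 6.3 |
| delta | 8.00 | 0 |
| delta | 15.0 | 0.8 |
| delta | 25.0 | 2.4 |
| delta | 30.0 | 4.1 |
| delta | 40.0 | 5.3 |

(each reading ± 0.5 percentage points)

- solid monomer is a solid; its amount is given per volume of the solution
- the numbers in the tables scatter with a standard deviation of 0.5 percentage points
- at the start none of the solid monomer is in solution

- north-west: doubling the dissolution coefficient of the solid monomer, all else as stated
- south-west: doubling the amount of initiator, all else as stated
- south-east: doubling the solubility of the solid monomer, all else as stated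

* the monomer in chains standing at 50 min, as a percentage of the solid monomer charged
* the change that raises the amount of monomer in chains at 50 min, in percent of the solid monomer charged most ("none" if none brings more than 2 percentage points) (north-west / south-west / south-east / none)
* amount of monomer in chains at 50 min, in percent of the solid monomer charged, after north-west

At 40.0 min the gamma run has 8.6 % of its charge in chains and the beta run 6.3 %. On logarithmic axes, these two scattered readings make that fraction fall as transfer agent to the power 0.395, which puts the flask at an estimated 7.33 % at that time.

How far does the flask climb by 50 min? The last two gamma readings give a power of time of 1.15, so this reckoning ends at 9.48 %.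

What does more initiator buy? The delta run doubles the charge and, at the same loading, the initiator. Its 5.3 % of a doubled charge is 1.45 times the amount in chains estimated for the flask. The charge changed together with the initiator, so taking that gain as the initiator's is an assumption; with the scatter of the readings in it, the assumption gives 0.533 for the initiator power, the order of the amount of monomer in chains in the amount of initiator at fixed time and transfer agent.

This reckoning therefore puts the flask with doubled initiator at 13.7 %. If chains grow in proportion to free monomer, doubled solubility gives a factor of 2, more than the 1.45 of initiator, so this reckoning picks south-east. No run varies the dissolution coefficient.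

The forecast gives 9.7 % (8.6 % to 10.9 %), above the 9.48 % of this reckoning, and 10.6 % after north-west, and it chooses south-east, holding that “solubility roughly doubles the rate”.

The flask gives 9.76 %, and south-east gains most, 14 percentage points, while north-west reaches 14.2 %.

    solid monomer ⇌ free monomer, rate k1*(cs1 - [free monomer]) while solid is left; crystals form when [free monomer] > cs1 (solubility = 15.0 mM, k = 0.0960 /min)
    free monomer + initiator → living end + monomer in chains (k = 1.70 /M/min)
    living end + transfer agent → dead chain (kL = 1.30 /M/min)
    free monomer + living end → monomer in chains + living end, rate k4*[living end]*[free monomer] (k = 270 /M/min)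

At 25.0 min the free monomer in the flask stands at 58.2 % of saturation. On the flask's 9.76 %, the initiator power promises a gain of 4.4 points from doubled initiator, and the flask with doubled initiator gains 3.7 points. For the neighbour flask with 0.24 mol% of initiator, the same power gives 4.69 %, and that neighbour holds 3.84 %.

All runs were generated by integration with constants of no real substance, noise included.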